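The dusk run at 1.3 mM and the midnight run at 4.1 mM both hold about the same share of substrate at 15.0 min, 75.5% and 75.9%, so at −30 °C the decay of substrate reads as first-order, with ionisation to intermediate and leaving ligand as the rate-limiting step in these two runs.

| flask | substrate | partner | temperature | remark | time |
|---|---|---|---|---|---|
| dusk | 1.3 mM | 1.8 equiv | −30 °C | run made earlier |  |
| noon | 2.1 mM | 1.8 equiv | 0 °C | run made earlier |  |
| midnight | 4.1 mM | 1.8 equiv | −30 °C | run made earlier |  |
| summer | 1 mM | 1.7 equiv | 0 °C | run made earlier |  |
| epsilon | 1.0 mM | 5.40 equiv | −25 °C |  | 6.0 min |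
| eta | 1.0 mM | 2.70 equiv | 25 °C |  | 6.0 min |
| beta | 4.0 mM | 0.450 equiv | 25 °C |  | 6.0 min |
| gamma | 1.0 mM | 1.80 equiv | 5 °C |  | 6.0 min |

- dusk (time / min: product / %, substrate / %): 1.33: 2.7, 96.4; 3.00: 7.2, 95.5; 8.00: 14.1, 85.6; 15.0: 25.2, 75.5
- noon (time / min: product / %, substrate / %): 0.833: 40.3, 58.5; 1.50: 57.9, 39.4; 2.50: 77.4, 21.7; 3.00: 82.6, 19.2
- midnight (time / min: product / %, substrate / %): 2.50: 4.6, 96.3; 6.00: 10.7, 90.4; 12.0: 20.2, 81.4; 15.0: 24.6, 75.9
- summer (time / min: product / %, substrate / %): 0.417: 25.0, 77.1; 1.00: 47.4, 52.4; 2.00: 69.2, 29.5; 3.00: 80.0, 18.4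

(each reading ± 1 percentage point)

- reactions considered so far: substrate <-> intermediate + leaving ligand; partner + intermediate -> product; partner -> decomposed reagent

* the flasks by amount of product, in percent of the substrate charged, highest first, at 6.0 min (epsilon / eta / beta / gamma)
* the amount of product, in percent of the substrate charged of the flask you put first, at 6.0 min
* the amount of product, in percent of the substrate charged of the flask you put last, at 6.0 min

Two readings give the clock, the dusk run for the cold end and the summer run for the warm end:

k(dusk) = 0.0187 min⁻¹, k(summer) = 0.646 min⁻¹, factor 34.5 from −30 °C to 0 °C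

Carrying that factor on at the same proportion per degree gives gamma:

k(gamma) = 1.17 min⁻¹, N(gamma) = 7.00

N is the turnover count: the substrate lifetimes that fit into the time allowed. While each intermediate goes on to product and not back to substrate, the substrate turned over is one minus exp(−N).

The ledger of partner, reckoned here and not by the forecast:

epsilon: c(partner) 5.40 mM; N = 0.203; product entry 0.184 mM, or 18.4%

beta: c(partner) 1.80 mM against c(substrate) 4.0 mM; partner is the limiting reagent, so product stays below 45.0%

gamma: c(partner) 1.80 mM; the count asks for nearly all of 1.0 mM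

eta: c(partner) 2.70 mM; N = 74.1

In gamma and eta the decomposition entry stays open. The summer run held 18.4% substrate at 3.00 min where its early constant gives 14.4%, a lag that this entry may explain; this reckoning does not size it. It leaves gamma against eta open.

The forecast gave eta > gamma > beta > epsilon, with 96% and 20%, and said of eta: “about 97% unless decomposition competes”.

The flasks give gamma > eta > beta > epsilon, with 85.1% and 19.2%.

    substrate ⇌ intermediate + leaving ligand (K = 2.78 × 10⁻⁶ M, k = 0.0177 s⁻¹, Ea = 65.0 kJ mol⁻¹, ΔH = −13.0 kJ mol⁻¹)
    partner + intermediate → product (k = 57000 M⁻¹ s⁻¹, Ea = 19.0 kJ mol⁻¹)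
    partner → decomposed reagent (k = 0.0138 s⁻¹, Ea = 74.0 kJ mol⁻¹)
    (constants at 5 °C)

In gamma, partner halves by decomposition alone in 0.84 min, while one substrate lifetime of the reckoning above takes 0.855 min. Partner in gamma stood at 0.313% of its charge at 3.00 min, when 3.50 of the 7.00 counted turnovers had passed, and by 6.0 min its books closed at 0.851 mM to product and 0.949 mM to decomposed reagent.

The neighbour flask, epsilon repeated at −10 °C, has N = 1.19, which gives 69.6%. It computes to 72.2% product, with 36.4% of its partner left.

(The data stem from a simulated flask from invented constants; scatter was added.)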